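## Retrosynthetic overview

1. The keto-phenol arm is the oxidised, opened form of an 8''–5' trans-dihydrobenzofuran (phenylcoumaran). The ring is kept until the last step because it holds the labile C8'' centre as a non-enolisable sp3 carbon.
2. The butyrolactone is disconnected to a 9'-alcohol and a 9-ester of a 2,3-dibenzylsuccinate. Its 8–8' bond comes from a one-electron oxidative cross-coupling of two enolates (unit A ester and unit B imide).
3. Units B and C come from one biomimetic 8''–5' phenoxy-radical dehydrodimerisation of a single N-feruloyl oxazolidinone. The same auxiliary sets C8'' as the enoyl radical and later C8' as the chelated enolate.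
4. Ring order: dihydrobenzofuran (step 2), then butyrolactone (step 6), then the dihydrobenzofuran is opened again (step 8). The three benzene rings are bought.

**Notation:**
- Xc = (4S)-4-benzyl-2-oxo-1,3-oxazolidin-3-yl, TBS = tert-butyldimethylsilyl, TMS = trimethylsilyl.
- Unit A (C1–C9) is the α-benzyl half of the lactone, unit B (primed) the β-benzyl half, and unit C (double-primed) the keto-alcohol arm.
- In dihydrobenzofuran names, C2 = C7'' and C3 = C8''.

**Assumption:** the target SMILES reads as (3R,4R) in the lactone and (S) at C8'', and methyl 3-(4-hydroxy-3-methoxyphenyl)propanoate is taken as a catalogue chemical.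

## Route

**Step 1**
Reactants: 1 (E)-ferulic acid; 2 (S)-4-benzyl-1,3-oxazolidin-2-one
Product: 6 N-feruloyl imide (E)-ArCH=CH-C(=O)Xc (Ar = 4-hydroxy-3-methoxyphenyl), via bis-TMS ferulate 3 (not isolated), via O-TMS feruloyl chloride 4 (not isolated), via O-TMS imide 5 (not isolated)
Conditions: HMDS (1.1 equiv), cat. TMSCl, CH2Cl2, reflux; (COCl)2, cat. DMF, 0 °C to rt, evaporate; 2, Et3N, cat. DMAP, CH2Cl2, 0 °C to rt; 10% aq. citric acid/MeOH work-up
Reagents that add atoms: none
Why: Transient O-silylation lets oxalyl chloride/DMF turn the silyl ester into the acid chloride for DMAP-catalysed N-acylation of the Evans auxiliary, the aryl TMS ether falls off in the mildly acidic work-up, and no stereocentre is formed.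

**Step 2**
Reactants: 6 N-feruloyl imide (two molecules)
Product: 9 (2R,3R)-trans-2-(4-hydroxy-3-methoxyphenyl)-7-methoxy-2,3-dihydrobenzofuran bearing C(=O)Xc at C3 plus (E)-CH=CH-C(=O)Xc at C5, via phenoxyl radical 7 (not isolated), via 8''-5' quinone methide 8 (not isolated)
Conditions: Ag2O (0.6 equiv), dry CH2Cl2, rt, dark, 24 h; SiO2 separation of the two trans diastereomers
Reagents that add atoms: none
Why: This is a biomimetic oxidative phenol coupling (8''–5' dehydrodimerisation) followed by 5-exo oxa-Michael closure of the rearomatised ring B phenol on the p-quinone methide, in which the C–C bond forms on the face of the s-cis, dipole-opposed N-enoyl imide rotamer left open by the 4-benzyl group (3R, modest bias of about 2–4:1, isomers separable because of the auxiliaries) and closure anti to the C3 acyl group gives the trans (2R) ring.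

**Step 3**
Reactants: 9 dihydrobenzofuran bis-imide
Product: 11 (2R,3R)-2-[4-(TBSO)-3-methoxyphenyl]-7-methoxy-2,3-dihydrobenzofuran bearing C(=O)Xc at C3 plus CH2CH2C(=O)Xc at C5, via dihydro bis-imide 10 (not isolated)
Conditions: H2 (1 atm), 10% Pd/C, imidazole (3 equiv), THF, rt; N2 purge; TBSCl (1.5 equiv), rt; filter
Reagents that add atoms: tert-butyldimethylsilyl chloride, CC(C)(C)[Si](C)(C)Cl
Why: Heterogeneous alkene hydrogenation, with imidazole tempering Pd/C so the benzylic C2–O bond is not hydrogenolysed, is followed in the same flask by imidazole-promoted silylation of the only free OH, and the stereocentres are untouched.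

**Step 4**
Reactants: 12 methyl 3-(4-hydroxy-3-methoxyphenyl)propanoate
Product: 13 methyl 3-[4-(TBSO)-3-methoxyphenyl]propanoate
Conditions: TBSCl, imidazole, DMF, rt
Reagents that add atoms: tert-butyldimethylsilyl chloride, CC(C)(C)[Si](C)(C)Cl
Why: Standard phenol silylation masks the oxidisable phenol of unit A for the enolate chemistry, and no stereocentre is involved.

**Step 5**
Reactants: 11 TBS dihydro bis-imide; 13 unit A ester
Product: 16 mixed succinate MeO2C-C8H(CH2ArA)-C8'H(C(=O)Xc)-CH2-(dihydrobenzofuran-5-yl) (8'R; 2R,3R; C8 epimer mixture; ArA = 4-(TBSO)-3-methoxyphenyl), via imide lithium enolate 14 (not isolated), via ester lithium enolate 15 (not isolated)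
Conditions: 11 (1 equiv) + 13 (2 equiv), LDA (3.1 equiv), THF, −78 °C, 30 min; Fe(acac)3 (3.2 equiv), −78 °C to rt
Reagents that add atoms: none
Why: In this oxidative enolate heterocoupling (single-electron oxidation of the mixed lithium enolates by trivalent iron, the laboratory counterpart of 8–8' radical coupling), LDA removes only an unhindered C8' proton because A(1,3) strain keeps the tertiary C8''–H of the other imide out of alignment, the new bond forms on the face of the chelated Z-enolate opposite the 4-benzyl group to set C8' as R (the future lactone C4), and C8 forms as an epimer mixture that step 7 corrects.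

**Step 6**
Reactants: 16 mixed succinate
Product: 18 (4R)-3-[4-(TBSO)-3-methoxybenzyl]-4-{[(2R,3S)-2-(4-(TBSO)-3-methoxyphenyl)-3-(hydroxymethyl)-7-methoxy-2,3-dihydrobenzofuran-5-yl]methyl}oxolan-2-one (C3 epimer mixture), via diol ester 17 (not isolated)
Conditions: NaBH4 (8 equiv), THF/H2O 4:1, 0 °C to rt; aq. NH4Cl
Reagents that add atoms: none
Why: Borohydride reductive cleavage of N-acyl oxazolidinones is chemoselective because the imide carbonyls are far more electrophilic than the methyl ester, the 9'-alkoxide then closes the γ-lactone by 5-exo transesterification (the O9'–C9 bond of the natural lactone), and C8', C7'' and C8'' are untouched.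

**Step 7**
Reactants: 18 bis-TBS lactone alcohol
Product: 19 (3R,4R)-3-(4-hydroxy-3-methoxybenzyl)-4-{[(2R,3S)-2-(4-hydroxy-3-methoxyphenyl)-3-(hydroxymethyl)-7-methoxy-2,3-dihydrobenzofuran-5-yl]methyl}oxolan-2-one
Conditions: DBU (3 equiv), MeCN/H2O 19:1, rt to 40 °C; citric acid work-up (pH 4)
Reagents that add atoms: none
Why: DBU/water cleaves aryl silyl ethers selectively, the same base equilibrates C3 through the lactone enolate to the thermodynamically favoured trans-3,4-dibenzyl lactone (3R, relayed from the fixed 4R centre), and C8'' has no acidifying neighbour at this stage.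

**Step 8**
Reactants: 19 phenylcoumaran lactone
Product: 22 target (3R,4R)-3-(4-hydroxy-3-methoxybenzyl)-4-{4-hydroxy-3-[(2S)-1-hydroxy-3-(4-hydroxy-3-methoxyphenyl)-3-oxopropan-2-yl]-5-methoxybenzyl}oxolan-2-one, via aryloxy quinone methide 20 (not isolated), via cyclic hemiketal 21 (not isolated)
Conditions: DDQ (1.05 equiv), MeCN/pH 7 phosphate buffer (NaH2PO4/Na2HPO4) 9:1, −10 to 0 °C, 20 min; aq. ascorbic acid quench
Reagents that add atoms: water, O
Why: Proposed new method: DDQ takes hydride from C7''–H (p-hydroxybenzylic and α-oxygenated, hence far more hydridic than the plain p-hydroxybenzylic CH2 groups), the resulting oxocarbenium/aryloxy quinone methide is captured by the large excess of buffered water faster than it loses C8''–H (solvent capture of α-oxygenated benzylic cations normally beats proton loss by orders of magnitude, whereas dry DDQ gives the benzofuran), and the hemiketal collapses to aryl ketone plus ring B phenol with C8'' (S) never becoming planar; the closest known reaction types are the DDQ/water cleavage of p-methoxybenzyl ethers and the DDQ oxidation of p-hydroxybenzylic carbinols to aryl ketones.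

## Compound list

| No. | Name | SMILES | Role |
|---|---|---|---|
| 1 | (E)-ferulic acid | COc1cc(/C=C/C(=O)O)ccc1O | starting material |
| 2 | (S)-4-benzyl-1,3-oxazolidin-2-one | O=C1N[C@@H](Cc2ccccc2)CO1 | starting material |
| 3 | trimethylsilyl (E)-3-[3-methoxy-4-(trimethylsilyloxy)phenyl]prop-2-enoate | COc1cc(/C=C/C(=O)O[Si](C)(C)C)ccc1O[Si](C)(C)C | intermediate (not isolated) |
| 4 | (E)-3-[3-methoxy-4-(trimethylsilyloxy)phenyl]prop-2-enoyl chloride | COc1cc(/C=C/C(=O)Cl)ccc1O[Si](C)(C)C | intermediate (not isolated) |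
| 5 | (S)-4-benzyl-3-{(E)-3-[3-methoxy-4-(trimethylsilyloxy)phenyl]prop-2-enoyl}oxazolidin-2-one | COc1cc(/C=C/C(=O)N2C(=O)OC[C@@H]2Cc2ccccc2)ccc1O[Si](C)(C)C | intermediate (not isolated) |
| 6 | (S)-4-benzyl-3-[(E)-3-(4-hydroxy-3-methoxyphenyl)prop-2-enoyl]oxazolidin-2-one | COc1cc(/C=C/C(=O)N2C(=O)OC[C@@H]2Cc2ccccc2)ccc1O | intermediate |
| 7 | phenoxyl radical of 6 | COc1cc(/C=C/C(=O)N2C(=O)OC[C@@H]2Cc2ccccc2)ccc1[O] | intermediate (not isolated) |
| 8 | 8''–5' coupled p-quinone methide, ring B rearomatised, C8'' arranged as in 9 | COC1=CC(=C[C@H](C(=O)N2C(=O)OC[C@@H]2Cc2ccccc2)c2cc(/C=C/C(=O)N3C(=O)OC[C@@H]3Cc3ccccc3)cc(OC)c2O)C=CC1=O | intermediate (not isolated) |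
| 9 | (2R,3R)-trans-dihydrobenzofuran bis-imide with (E)-enoyl imide at C5 | COc1cc(ccc1O)[C@@H]1Oc2c(OC)cc(/C=C/C(=O)N3C(=O)OC[C@@H]3Cc3ccccc3)cc2[C@H]1C(=O)N1C(=O)OC[C@@H]1Cc1ccccc1 | intermediate |
| 10 | (2R,3R)-dihydro bis-imide, propanoyl imide at C5, free phenol | COc1cc(ccc1O)[C@@H]1Oc2c(OC)cc(CCC(=O)N3C(=O)OC[C@@H]3Cc3ccccc3)cc2[C@H]1C(=O)N1C(=O)OC[C@@H]1Cc1ccccc1 | intermediate (not isolated) |
| 11 | TBS ether of 10 | COc1cc(ccc1O[Si](C)(C)C(C)(C)C)[C@@H]1Oc2c(OC)cc(CCC(=O)N3C(=O)OC[C@@H]3Cc3ccccc3)cc2[C@H]1C(=O)N1C(=O)OC[C@@H]1Cc1ccccc1 | intermediate |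
| 12 | methyl 3-(4-hydroxy-3-methoxyphenyl)propanoate | COC(=O)CCc1ccc(O)c(OC)c1 | starting material |
| 13 | methyl 3-[4-(tert-butyldimethylsilyloxy)-3-methoxyphenyl]propanoate | COC(=O)CCc1ccc(O[Si](C)(C)C(C)(C)C)c(OC)c1 | intermediate |
| 14 | Z lithium enolate of 11 at C8' | [Li+].COc1cc(ccc1O[Si](C)(C)C(C)(C)C)[C@@H]1Oc2c(OC)cc(C/C=C(\[O-])N3C(=O)OC[C@@H]3Cc3ccccc3)cc2[C@H]1C(=O)N1C(=O)OC[C@@H]1Cc1ccccc1 | intermediate (not isolated) |
| 15 | lithium enolate of 13 | [Li+].COC([O-])=CCc1ccc(O[Si](C)(C)C(C)(C)C)c(OC)c1 | intermediate (not isolated) |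
| 16 | mixed succinate, 8'R, (2R,3R), C8 epimer mixture (that centre left open) | COc1cc(ccc1O[Si](C)(C)C(C)(C)C)[C@@H]1Oc2c(OC)cc(C[C@@H](C(=O)N3C(=O)OC[C@@H]3Cc3ccccc3)C(Cc3ccc(O[Si](C)(C)C(C)(C)C)c(OC)c3)C(=O)OC)cc2[C@H]1C(=O)N1C(=O)OC[C@@H]1Cc1ccccc1 | intermediate |
| 17 | 9',9''-diol methyl ester, 8'R, (2R,3S), C8 open | COc1cc(ccc1O[Si](C)(C)C(C)(C)C)[C@@H]1Oc2c(OC)cc(C[C@@H](CO)C(Cc3ccc(O[Si](C)(C)C(C)(C)C)c(OC)c3)C(=O)OC)cc2[C@H]1CO | intermediate (not isolated) |
| 18 | bis-TBS lactone alcohol, 4R, (2R,3S), C3 epimer mixture (that centre left open) | COc1cc(ccc1O[Si](C)(C)C(C)(C)C)[C@@H]1Oc2c(OC)cc(C[C@H]3COC(=O)C3Cc3ccc(O[Si](C)(C)C(C)(C)C)c(OC)c3)cc2[C@H]1CO | intermediate |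
| 19 | (3R,4R)-lactone carrying the (2R,3S)-phenylcoumaran, both phenols free | COc1cc(ccc1O)[C@@H]1Oc2c(OC)cc(C[C@H]3COC(=O)[C@@H]3Cc3ccc(O)c(OC)c3)cc2[C@H]1CO | intermediate |
| 20 | C7'' aryloxy p-quinone methide of 19 | COC1=CC(=C2Oc3c(OC)cc(C[C@H]4COC(=O)[C@@H]4Cc4ccc(O)c(OC)c4)cc3[C@H]2CO)C=CC1=O | intermediate (not isolated) |
| 21 | 2-hydroxy-2-aryl-2,3-dihydrobenzofuran (cyclic hemiketal, C7'' open) | COc1cc(ccc1O)C1(O)Oc2c(OC)cc(C[C@H]3COC(=O)[C@@H]3Cc3ccc(O)c(OC)c3)cc2[C@H]1CO | intermediate (not isolated) |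
| 22 | CNP0191394.1, (3R,4R,8''S) | COc1cc(C[C@H]2C(=O)OC[C@@H]2Cc2cc(OC)c(O)c([C@@H](CO)C(=O)c3ccc(O)c(OC)c3)c2)ccc1O | target |

## Step count and risks

- **Total step count:** 8.
- **Longest linear sequence:** 7 (steps 1, 2, 3, 5, 6, 7, 8). Step 4 is a one-step side branch.

The three steps most likely to fail are 2, 5 and 8, with step 8 the riskiest.

**Step 2.** The risks are mass balance and facial bias. The 8–O–4' and 8–8' coupling modes compete, 9 can be oxidised further, and the selectivity expected from the unchelated imide is only modest.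

The fallback is a cross-coupling instead of a homo-coupling:
- It sets out from 6. Part of 6 is hydrogenated (H2, Pd/C, EtOAc) to the saturated imide (S)-4-benzyl-3-[3-(4-hydroxy-3-methoxyphenyl)propanoyl]oxazolidin-2-one F1.
- The rest of 6 is added by syringe pump to F1 (3 equiv) and Ag2O in CH2Cl2.
- The phenoxyl radical of the saturated imide F2 has no spin density on its side chain, so it can bond only through C5 or O4. It meets radical 7, which removes the 8–8' mode and gives a product with no conjugated side chain to over-oxidise.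
- The resulting cross-coupled quinone methide F3 closes to 10, where the route is rejoined at the silylation half of step 3.
- Excess F1 is recovered, and the diastereomers are separated as 11.

**Step 5.** The risks are homocoupling of either enolate, Claisen-type attack of enolate 15 on the non-enolised imide, and E1cB opening if C8''–H is removed after all.

The fallback is a two-electron SN2 displacement instead of a one-electron coupling:
- It sets out from 13. Enolate 15 is hydroxylated with 2-(phenylsulfonyl)-3-phenyloxaziridine to racemic methyl 2-hydroxy-3-[4-(tert-butyldimethylsilyloxy)-3-methoxyphenyl]propanoate F4.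
- Tf2O/2,6-lutidine (CH2Cl2, −78 °C) converts F4 into methyl 3-[4-(tert-butyldimethylsilyloxy)-3-methoxyphenyl]-2-(trifluoromethylsulfonyloxy)propanoate F5.
- Enolate 14, made alone from 11 with one equivalent of LDA, displaces the triflate at −78 °C on the same open face.
- This returns to 16. Racemic F5 is acceptable because C8 is equilibrated in step 7.

**Step 8.** The risks are aromatisation of 20 to the 2-arylbenzofuran, which destroys C8'', and over-oxidation of the freed ring B phenol.

The fallback is a radical C–H oxygenation on the masked phenols instead of hydride abstraction on the free phenol: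
- It sets out from 18. DBU in dry toluene leaves the silyl ethers in place and gives the trans-(3R,4R) bis-TBS lactone alcohol F6.
- Aerobic peroxidation (N-hydroxyphthalimide 10 mol %, Co(OAc)2 1 mol %, O2, MeCN, rt) goes through a carbon radical at C7'' and not a cation, so loss of C8''–H is not on the pathway. It gives the C7'' hydroperoxide (2-hydroperoxy-2-aryl-2,3-dihydrobenzofuran) F7.
- Me2S reduces F7 to the bis-TBS cyclic hemiketal F8, which opens to the bis-TBS keto-phenol F9.
- Et3N·3HF in MeCN (near neutral) removes both silyl groups and returns to 22.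

## Further compounds

F1 | step 2 | (S)-4-benzyl-3-[3-(4-hydroxy-3-methoxyphenyl)propanoyl]oxazolidin-2-one | COc1cc(CCC(=O)N2C(=O)OC[C@@H]2Cc2ccccc2)ccc1O
F2 | step 2 | phenoxyl radical of the saturated imide | COc1cc(CCC(=O)N2C(=O)OC[C@@H]2Cc2ccccc2)ccc1[O]
F3 | step 2 | cross-coupled quinone methide (saturated side chain on ring B, C8'' arranged as in 10) | COC1=CC(=C[C@H](C(=O)N2C(=O)OC[C@@H]2Cc2ccccc2)c2cc(CCC(=O)N3C(=O)OC[C@@H]3Cc3ccccc3)cc(OC)c2O)C=CC1=O
F4 | step 5 | methyl 2-hydroxy-3-[4-(tert-butyldimethylsilyloxy)-3-methoxyphenyl]propanoate (racemic) | COC(=O)C(O)Cc1ccc(O[Si](C)(C)C(C)(C)C)c(OC)c1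
F5 | step 5 | methyl 3-[4-(tert-butyldimethylsilyloxy)-3-methoxyphenyl]-2-(trifluoromethylsulfonyloxy)propanoate (racemic) | COC(=O)C(Cc1ccc(O[Si](C)(C)C(C)(C)C)c(OC)c1)OS(=O)(=O)C(F)(F)F
F6 | step 8 | trans-(3R,4R) bis-TBS lactone alcohol | COc1cc(ccc1O[Si](C)(C)C(C)(C)C)[C@@H]1Oc2c(OC)cc(C[C@H]3COC(=O)[C@@H]3Cc3ccc(O[Si](C)(C)C(C)(C)C)c(OC)c3)cc2[C@H]1CO
F7 | step 8 | C7'' hydroperoxide (2-hydroperoxy-2-aryl-2,3-dihydrobenzofuran) | COc1cc(ccc1O[Si](C)(C)C(C)(C)C)C1(OO)Oc2c(OC)cc(C[C@H]3COC(=O)[C@@H]3Cc3ccc(O[Si](C)(C)C(C)(C)C)c(OC)c3)cc2[C@H]1CO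
F8 | step 8 | bis-TBS cyclic hemiketal | COc1cc(ccc1O[Si](C)(C)C(C)(C)C)C1(O)Oc2c(OC)cc(C[C@H]3COC(=O)[C@@H]3Cc3ccc(O[Si](C)(C)C(C)(C)C)c(OC)c3)cc2[C@H]1CO
F9 | step 8 | bis-TBS keto-phenol | COc1cc(C[C@H]2C(=O)OC[C@@H]2Cc2cc(OC)c(O)c([C@@H](CO)C(=O)c3ccc(O[Si](C)(C)C(C)(C)C)c(OC)c3)c2)ccc1O[Si](C)(C)C(C)(C)C
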